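Ring B (the phthalide benzene ring) carries the formyl-level carbon C3 on C3a, meta to O5 and O7, and the carboxyl carbon C1 on C7a beside O7: the polarity pattern of a 3-alkoxyaryne. The route therefore disconnects C3a–C3 and C7a–C1 together. In one flask a C3a–C7a aryne adds 2-lithio-1,3-dithiane at C3a and the resulting C7a aryllithium is carboxylated; no ring closes. The precursor is a bromoarene with Br on C7a and OMe on C5, whose O7 and C6 side-chain carbon (as CH2O) are tied in an acetonide. Hydrolysis then gives the lactol, C3 is set by acylative dynamic kinetic resolution, and the lactol is released last.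

Key step: step 4

Assumption: the free C3 lactol epimerises through its open formyl acid only under acid or base catalysis and is taken to hold its configuration under neutral, cold conditions; it is therefore liberated in the last step.

Design remark: the C6 side-chain carbon enters at the alcohol oxidation level, tied to O7 as an acetonide. This keeps the bromoarene skeleton (Br on C7a, O on C7 and C5, one carbon on C6) and avoids both a late benzylic C–H oxidation beside the lactol and a Lewis-acid ether cleavage at O7.

Step 1
Reactants: 1 2-bromo-5-methoxyphenol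
Product: 2 3-bromo-2-hydroxy-6-methoxybenzaldehyde
Conditions: MgCl2, Et3N, paraformaldehyde, MeCN, reflux; then 1 M HCl
Reagents that add atoms: formaldehyde (used as paraformaldehyde), C=O
Why: Magnesium-phenoxide-directed ortho-formylation (Casnati–Skattebøl reaction) delivers formaldehyde only to the free ortho position between OH and OMe, the bromine blocking the other one, and a second equivalent of formaldehyde accepts the hydride to give the aldehyde.

Step 2
Reactants: 2 3-bromo-2-hydroxy-6-methoxybenzaldehyde
Product: 3 6-bromo-2-(hydroxymethyl)-3-methoxyphenol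
Conditions: NaBH4, MeOH, 0 °C
Reagents that add atoms: none
Why: Chemoselective borohydride reduction of the aryl aldehyde should give the salicyl alcohol and leave the aryl bromide untouched.

Step 3
Reactants: 3 6-bromo-2-(hydroxymethyl)-3-methoxyphenol
Product: 4 bromo acetonide (8-bromo-5-methoxy-2,2-dimethyl-4H-1,3-benzodioxine)
Conditions: 2,2-dimethoxypropane, p-TsOH·H2O (cat.), acetone, rt
Reagents that add atoms: 2,2-dimethoxypropane, COC(C)(C)OC
Why: Acid-catalysed transketalisation closes the six-membered isopropylidene acetal of the salicyl alcohol, masking O7 and the benzylic oxygen in one base-stable group whose aryl oxygen later directs the aryne addition.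

Step 4
Reactants: 4 bromo acetonide (8-bromo-5-methoxy-2,2-dimethyl-4H-1,3-benzodioxine); 5 1,3-dithiane; 6 carbon dioxide
Product: 10 dithianyl acid (7-(1,3-dithian-2-yl)-5-methoxy-2,2-dimethyl-4H-1,3-benzodioxine-8-carboxylic acid), via 2-lithio-1,3-dithiane 7 (not isolated), via aryne 8 (not isolated), via aryllithium 9 (not isolated)
Conditions: 5 (2.2 equiv), n-BuLi, THF, −30 °C; 4, then lithium 2,2,6,6-tetramethylpiperidide (LiTMP, 1.3 equiv), −78 to −45 °C; CO2 gas, −78 °C to rt; 1 M HCl to pH 4, 0 °C
Reagents that add atoms: none
Why: Proposed new method: LiTMP removes the only proton next to bromine (C3a–H) and loss of LiBr gives aryne 8; carbanion 7 adds at C3a, the aryne carbon remote from O7, because the developing C7a carbanion is stabilised inductively and by lithium chelation to the acetal oxygen, and aryllithium 9 is then carboxylated at C7a. The closest known reaction type is the carbolithiation of 3-alkoxyarynes by organolithiums or lithiated nitriles with capture of the ortho-alkoxy aryllithium by CO2 or other electrophiles; a sulfur-stabilised formyl anion equivalent is not established as the nucleophile in this three-component format. No ring closes and no stereocentre is formed. The step needs regioselective addition, secured by O7 beside the aryne bond, and carboxylation of 9 before it is protonated by the more acidic dithiane C–H or by the amine, secured by keeping 9 cold and admitting CO2 at once; the hindered amide LiTMP should not compete as a nucleophile.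

Step 5
Reactants: 10 dithianyl acid (7-(1,3-dithian-2-yl)-5-methoxy-2,2-dimethyl-4H-1,3-benzodioxine-8-carboxylic acid)
Product: 12 racemic acetonide lactol ((3RS)-3-hydroxy-5-methoxyphthalide bearing a CMe2 bridge between O7 and the 6-CH2O group), via formyl acid 11 (not isolated)
Conditions: PhI(OCOCF3)2, NaHCO3, MeCN/H2O (9:1), 0 °C; then 1 M HCl to pH 4
Reagents that add atoms: water, O
Why: Oxidative dethioacetalisation with the trivalent iodine reagent (S-activation then hydrolysis) unmasks the aldehyde, which the neighbouring carboxylic acid captures by 5-exo-trig addition to give the lactol as a racemate, while the bicarbonate buffer protects the acetonide.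

Step 6
Reactants: 12 racemic acetonide lactol
Product: 13 (3R)-propanoate of the acetonide lactol ((3R)-5-methoxy-3-(propanoyloxy)phthalide bearing the CMe2 bridge between O7 and the 6-CH2O group)
Conditions: 2-phenyl-2,3-dihydrobenzo[d]imidazo[2,1-b]thiazole (BTM, 10 mol %) of the handedness that delivers (3R)-13, (EtCO)2O, i-Pr2NEt, CHCl3, 0 °C
Reagents that add atoms: propanoic anhydride, CCC(=O)OC(=O)CC
Why: Acylative dynamic kinetic resolution of a 3-hydroxyphthalide: the amine racemises the lactol through its ring-opened formyl carboxylate while the chiral N-acyl isothiouronium acylates one enantiomer faster, so C3 is set under catalyst control, the 3R sense being decided by the hand of this catalyst.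

Step 7
Reactants: 13 (3R)-propanoate of the acetonide lactol
Product: 14 (3R)-7-hydroxy-6-(hydroxymethyl)-5-methoxy-3-(propanoyloxy)phthalide
Conditions: 1 M aq. HCl, THF, rt
Reagents that add atoms: none
Why: Acid hydrolysis of the aryl alkyl isopropylidene ketal releases the C7 phenol and the benzylic alcohol, while the acylal ester should resist dilute acid at rt and no bond to C3 is broken, so the 3R centre is retained.

Step 8
Reactants: 15 atraric acid (methyl 2,4-dihydroxy-3,6-dimethylbenzoate)
Product: 16 methyl 2-hydroxy-4-methoxy-3,6-dimethylbenzoate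
Conditions: MeI (1.1 equiv), K2CO3, acetone, reflux
Reagents that add atoms: iodomethane, CI
Why: Williamson ether synthesis is selective for the 4-OH because the 2-OH is locked in a hydrogen bond to the ester carbonyl and flanked by a methyl group.

Step 9
Reactants: 16 methyl 2-hydroxy-4-methoxy-3,6-dimethylbenzoate
Product: 17 2-hydroxy-4-methoxy-3,6-dimethylbenzoic acid
Conditions: KOH, DMSO/H2O, 80 °C; then 1 M HCl, 0 °C
Reagents that add atoms: potassium hydroxide, [K+].[OH-]
Why: Saponification of the hindered salicylate ester under forcing alkaline conditions gives the stable dianion of the acid, and cold acidification avoids decarboxylation.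

Step 10
Reactants: 14 (3R)-7-hydroxy-6-(hydroxymethyl)-5-methoxy-3-(propanoyloxy)phthalide; 17 2-hydroxy-4-methoxy-3,6-dimethylbenzoic acid
Product: 18 3-O-propanoyl target ([(3R)-7-hydroxy-5-methoxy-1-oxo-3-(propanoyloxy)-1,3-dihydroisobenzofuran-6-yl]methyl 2-hydroxy-4-methoxy-3,6-dimethylbenzoate)
Conditions: PPh3, diisopropyl azodicarboxylate, THF, 0 °C to rt
Reagents that add atoms: none
Why: Mitsunobu reaction: the primary benzylic alcohol is activated as its oxyphosphonium and displaced in an SN2 step by the carboxylate of the far more acidic CO2H, not by the chelated phenols, which suits the hindered acid and leaves the C3 acylal untouched.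

Step 11
Reactants: 18 3-O-propanoyl target
Product: 19 target ([(3R)-3,7-dihydroxy-5-methoxy-1-oxo-1,3-dihydroisobenzofuran-6-yl]methyl 2-hydroxy-4-methoxy-3,6-dimethylbenzoate)
Conditions: immobilised Candida antarctica lipase B, n-BuOH, MTBE/THF, 25 °C; filtration, evaporation below rt
Reagents that add atoms: none
Why: Lipase-catalysed transesterification removes the unhindered propanoyl group by acyl–oxygen cleavage under neutral, base-free conditions, so the C3–O bond and the 3R configuration are kept, while the hindered aryl ester and the lactone should not be substrates and the 3R ester maps onto the enantiomer that this enzyme prefers for cyclic benzylic alcohols.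

Compound list
1 | 2-bromo-5-methoxyphenol | COc1ccc(Br)c(O)c1 | starting material
2 | 3-bromo-2-hydroxy-6-methoxybenzaldehyde | COc1ccc(Br)c(O)c1C=O | intermediate
3 | 6-bromo-2-(hydroxymethyl)-3-methoxyphenol | COc1ccc(Br)c(O)c1CO | intermediate
4 | 8-bromo-5-methoxy-2,2-dimethyl-4H-1,3-benzodioxine (key-step precursor; Br on C7a) | COc1ccc(Br)c2OC(C)(C)OCc12 | intermediate
5 | 1,3-dithiane | C1CSCSC1 | starting material
6 | carbon dioxide | O=C=O | starting material
7 | 2-lithio-1,3-dithiane | [Li]C1SCCCS1 | intermediate
8 | 5-methoxy-2,2-dimethyl-7,8-didehydro-4H-1,3-benzodioxine (C3a–C7a aryne) | COC1=CC#CC2=C1COC(C)(C)O2 | intermediate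
9 | 7-(1,3-dithian-2-yl)-8-lithio-5-methoxy-2,2-dimethyl-4H-1,3-benzodioxine | COc1cc(C2SCCCS2)c([Li])c2OC(C)(C)OCc12 | intermediate
10 | 7-(1,3-dithian-2-yl)-5-methoxy-2,2-dimethyl-4H-1,3-benzodioxine-8-carboxylic acid (key-step product) | COc1cc(C2SCCCS2)c(C(=O)O)c2OC(C)(C)OCc12 | intermediate
11 | 7-formyl-5-methoxy-2,2-dimethyl-4H-1,3-benzodioxine-8-carboxylic acid | COc1cc(C=O)c(C(=O)O)c2OC(C)(C)OCc12 | intermediate
12 | (3RS)-3-hydroxy-5-methoxyphthalide with a CMe2 bridge between O7 and the 6-CH2O group (racemic acetonide lactol) | COc1cc2c(c3OC(C)(C)OCc13)C(=O)OC2O | intermediate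
13 | (3R)-5-methoxy-3-(propanoyloxy)phthalide with the CMe2 bridge between O7 and the 6-CH2O group | COc1cc2c(c3OC(C)(C)OCc13)C(=O)O[C@H]2OC(=O)CC | intermediate
14 | (3R)-7-hydroxy-6-(hydroxymethyl)-5-methoxy-3-(propanoyloxy)phthalide | COc1cc2c(c(O)c1CO)C(=O)O[C@H]2OC(=O)CC | intermediate
15 | atraric acid (methyl 2,4-dihydroxy-3,6-dimethylbenzoate) | COC(=O)c1c(C)cc(O)c(C)c1O | starting material
16 | methyl 2-hydroxy-4-methoxy-3,6-dimethylbenzoate | COC(=O)c1c(C)cc(OC)c(C)c1O | intermediate
17 | 2-hydroxy-4-methoxy-3,6-dimethylbenzoic acid | COc1cc(C)c(C(=O)O)c(O)c1C | intermediate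
18 | [(3R)-7-hydroxy-5-methoxy-1-oxo-3-(propanoyloxy)-1,3-dihydroisobenzofuran-6-yl]methyl 2-hydroxy-4-methoxy-3,6-dimethylbenzoate | COc1cc(C)c(C(=O)OCc2c(OC)cc3c(c2O)C(=O)O[C@H]3OC(=O)CC)c(O)c1C | intermediate
19 | [(3R)-3,7-dihydroxy-5-methoxy-1-oxo-1,3-dihydroisobenzofuran-6-yl]methyl 2-hydroxy-4-methoxy-3,6-dimethylbenzoate (CNP0398000.1) | COc1cc(C)c(C(=O)OCc2c(OC)cc3c(c2O)C(=O)O[C@H]3O)c(O)c1C | target

Total steps: 11. Longest linear sequence: 9 steps (steps 1 to 7, then 10 and 11).

Steps most likely to fail

1. Step 4 (Proposed new method). Proton transfer from the acidic dithiane C–H, or from the amine, to aryllithium 9 may outrun carboxylation, and halogen–metal side reactions may consume 4. Fallback by known chemistry: setting out from 4, bromine–lithium exchange (n-BuLi, THF, −78 °C) and CO2 would give 5-methoxy-2,2-dimethyl-4H-1,3-benzodioxine-8-carboxylic acid F1. Carboxylate-directed ortho-lithiation of F1 at its only ortho C–H (s-BuLi, TMEDA, THF, −78 °C), formylation with DMF and acidification to pH 4 would give formyl acid 11 and hence lactol 12, where the route is rejoined.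

2. Step 11. The enzyme may turn over the bulky substrate slowly, and the freed lactol may lose configuration during a long reaction. Fallback: setting out from 12, camphorsulfonic acid in MeOH would remove the acetonide and close the pseudo ester racemic 7-hydroxy-6-(hydroxymethyl)-3,5-dimethoxyphthalide F2. Mitsunobu esterification with 17 would give the racemic 3-O-methyl pseudo ester of the target F3, and dilute aqueous HCl in THF would hydrolyse the acetal to the racemic target F4. Preparative chromatography on a chiral stationary phase (neutral eluent, subambient temperature) would then deliver 19.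

3. Step 6. Enantioselection may be insufficient for this peri-alkoxy lactol. Fallback: setting out from 12, non-selective propanoylation ((EtCO)2O, DMAP, Et3N, CH2Cl2) would give the racemic propanoate of the acetonide lactol F5, and preparative chromatography on a chiral stationary phase would deliver 13.

Further compounds
F1 | step 4 | 5-methoxy-2,2-dimethyl-4H-1,3-benzodioxine-8-carboxylic acid | COc1ccc(C(=O)O)c2OC(C)(C)OCc12
F2 | step 11 | racemic 7-hydroxy-6-(hydroxymethyl)-3,5-dimethoxyphthalide | COc1cc2c(c(O)c1CO)C(=O)OC2OC
F3 | step 11 | racemic (7-hydroxy-3,5-dimethoxy-1-oxo-1,3-dihydroisobenzofuran-6-yl)methyl 2-hydroxy-4-methoxy-3,6-dimethylbenzoate | COc1cc(C)c(C(=O)OCc2c(OC)cc3c(c2O)C(=O)OC3OC)c(O)c1C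
F4 | step 11 | racemic (3,7-dihydroxy-5-methoxy-1-oxo-1,3-dihydroisobenzofuran-6-yl)methyl 2-hydroxy-4-methoxy-3,6-dimethylbenzoate | COc1cc(C)c(C(=O)OCc2c(OC)cc3c(c2O)C(=O)OC3O)c(O)c1C
F5 | step 6 | racemic 5-methoxy-3-(propanoyloxy)phthalide with the CMe2 bridge between O7 and the 6-CH2O group | COc1cc2c(c3OC(C)(C)OCc13)C(=O)OC2OC(=O)CC
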